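**Retrosynthetic overview**
1. The plan rests on the benzene ring of the target: C1 carries CO2H, C2 and C4 carry OH, C6 carries the (8Z,10R)-10-acetoxypentadec-8-enyl chain. Without the carboxyl carbon and the acetyl group this is a 5-alkylresorcinol, with the two oxygens meta to each other and the chain meta to both.
2. That ring, the only ring, is closed in step 6 from cyclobutenone 10 (which supplies C4 with its oxygen, C5, C6 with the chain, and C1) and ynol ether 15 (which supplies C3 and C2 with its oxygen). Bonds C3–C4 and C1–C2 form in a ketene–alkyne [2+2] step, and C4–C5 in a six-electron electrocyclisation.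
3. Cyclobutenone 10 comes from the Grignard reagent of (Z)-bromide 6 and 3-ethoxycyclobutenone 7. Bromide 6 comes from (R)-oct-1-yn-3-ol 1, which brings the only stereocentre, and 1,7-dibromoheptane 3, followed by Lindlar reduction. Ynol ether 15 comes from 2-(trimethylsilyl)ethanol 11 and trichloroethylene 12.
4. After the annulation, fluoride frees both phenols and the chain hydroxyl. The phenols are then capped as triisopropylsilyl ethers, bromination and bromine–lithium exchange/CO2 place the carboxyl group beside the chain, the chain hydroxyl is acetylated, and buffered fluoride removes the aryl silyl ethers.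

Key step: step 6

Remark: compounds 1, 3, 7, 11 and 12 are taken as commercial; in the symmetric bis(silyl ether) 22 the ring carbons C1 and C5 on either side of the chain are equivalent, so either bromination site leads to the target.

**Route**

Step 1
Reactants: 1 (R)-oct-1-yn-3-ol
Product: 2 (R)-tert-butyldimethyl(oct-1-yn-3-yloxy)silane
Conditions: TBSCl (1.2 equiv), imidazole (2.5 equiv), DMF, 0 °C → rt
Reagents that add atoms: tert-butyldimethylsilyl chloride, CC(C)(C)[Si](C)(C)Cl
Why: Imidazole-promoted O-silylation of a secondary propargylic alcohol is routine and breaks no bond at the carbinol carbon, so the (R) centre brought in with 1 is carried through unchanged.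

Step 2
Reactants: 2 (R)-tert-butyldimethyl(oct-1-yn-3-yloxy)silane; 3 1,7-dibromoheptane
Product: 5 (R)-[(15-bromopentadec-7-yn-6-yl)oxy](tert-butyl)dimethylsilane, via lithium acetylide 4 (not isolated)
Conditions: n-BuLi (1.05 equiv), THF, −78 → −20 °C; then 3 (4 equiv), DMPU, −20 °C → rt
Reagents that add atoms: none
Why: SN2 alkylation of a lithium acetylide by a primary bromide in THF/DMPU is standard, the large excess of the symmetric dibromide (recoverable by distillation) should hold back double alkylation, and the propargylic silyl ether is not deprotonated under these conditions.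

Step 3
Reactants: 5 (R)-[(15-bromopentadec-7-yn-6-yl)oxy](tert-butyl)dimethylsilane
Product: 6 tert-butyl{[(6R,7Z)-15-bromopentadec-7-en-6-yl]oxy}dimethylsilane
Conditions: H2 (1 atm), Pd/CaCO3 poisoned with Pb(OAc)2 (Lindlar catalyst), quinoline, hexane, rt, stopped after one equivalent of H2
Reagents that add atoms: none
Why: Lindlar semihydrogenation delivers both hydrogens to the same face of the alkyne on the poisoned palladium surface and so should set the (Z)-alkene, while the primary bromide and the silyl ether are inert.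

Step 4
Reactants: 6 tert-butyl{[(6R,7Z)-15-bromopentadec-7-en-6-yl]oxy}dimethylsilane; 7 3-ethoxycyclobut-2-en-1-one
Product: 10 3-[(8Z,10R)-10-(tert-butyldimethylsilyloxy)pentadec-8-en-1-yl]cyclobut-2-en-1-one, via Grignard reagent 8 (not isolated), via bromomagnesium alkoxide 9 (not isolated)
Conditions: Mg turnings, THF, rt → 40 °C; then 7 (1.3 equiv), THF, −78 → 0 °C; then 1 M HCl, THF, 0 °C
Reagents that add atoms: water, O
Why: 1,2-Addition of a primary alkyl Grignard reagent to the carbonyl group of the vinylogous ester, followed by acid hydrolysis of the β-ethoxy allylic carbinol (a Stork–Danheiser-type carbonyl transposition on the four-membered ring), is a standard entry to 3-alkylcyclobutenones, and the secondary silyl ether should survive the brief cold dilute acid.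

Step 5
Reactants: 11 2-(trimethylsilyl)ethanol; 12 trichloroethylene
Product: 15 [2-(ethynyloxy)ethyl]trimethylsilane, via dichlorovinyl ether 13 (not isolated), via lithium alkoxyacetylide 14 (not isolated)
Conditions: KH (1.1 equiv), THF, 0 °C; 12 (1.05 equiv), −50 °C → rt; then n-BuLi (2.4 equiv), −78 → −40 °C; then H2O, −78 °C; distilled under reduced pressure, stored cold
Reagents that add atoms: none
Why: Addition–elimination of the potassium alkoxide on trichloroethylene to the (E)-1,2-dichlorovinyl ether, then elimination of HCl and chlorine–lithium exchange with n-BuLi and protonation, is the established one-flask route from an alcohol to a terminal ynol ether, and a primary alkyl ynol ether should be stable enough to isolate.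

Step 6
Reactants: 10 3-[(8Z,10R)-10-(tert-butyldimethylsilyloxy)pentadec-8-en-1-yl]cyclobut-2-en-1-one; 15 [2-(ethynyloxy)ethyl]trimethylsilane
Product: 20 3-[(8Z,10R)-10-(tert-butyldimethylsilyloxy)pentadec-8-en-1-yl]-5-[2-(trimethylsilyl)ethoxy]phenol, via vinylketene 16 (not isolated), via alkenylcyclobutenone 17 (not isolated), via dienylketene 18 (not isolated), via cyclohexadienone 19 (not isolated)
Conditions: 15 (2 equiv), toluene, 80 °C, sealed tube, Ar; then K2CO3, MeOH, rt (returns 20 from any aryl ester formed by ketene capture)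
Reagents that add atoms: none
Why: At 80 °C cyclobutenone 10 should open reversibly by a four-electron electrocyclic reaction to vinylketene 16, whose carbonyl carbon is attacked by the nucleophilic unsubstituted carbon of ynol ether 15 while its α-carbon bonds to the oxygen-bearing alkyne carbon, giving 17 by a [2+2] cycloaddition. A second four-electron opening gives dienylketene 18, which closes the only ring of the step by a thermally allowed six-electron electrocyclisation between the ketene carbon and the terminal methylene to give 19, and tautomerisation delivers phenol 20. This is the Danheiser benzannulation of a 3-alkylcyclobutenone with an alkoxyalkyne, the known route to 5-alkylresorcinol monoethers. No stereocentre is created, and the carbinol centre and the (Z)-alkene of the chain are remote and are not touched. The selectivity needed is regiochemical (the two oxygens meta to each other and the chain meta to both) and is fixed by the polarisation of the ynol ether, while chemoselectivity rests on the isolated alkene and the silyl ether being inert to ketenes at this temperature. The ynol ether carries a primary alkyl group, so its retro-ene loss of ketene should need a higher temperature than the annulation, and it is used in excess.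

Step 7
Reactants: 20 3-[(8Z,10R)-10-(tert-butyldimethylsilyloxy)pentadec-8-en-1-yl]-5-[2-(trimethylsilyl)ethoxy]phenol
Product: 21 5-[(8Z,10R)-10-hydroxypentadec-8-en-1-yl]benzene-1,3-diol
Conditions: Bu4NF (6 equiv), DMF, 80 °C, Ar; aq. NH4Cl work-up
Reagents that add atoms: none
Why: Fluoride attack at silicon should fragment the aryl 2-(trimethylsilyl)ethyl ether by 1,2-elimination to the phenoxide, ethene and Me3SiF and at the same time cleave the secondary TBS ether, and the forcing temperature is acceptable because the substrate holds only an isolated (Z)-alkene, an alcohol and phenols.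

Step 8
Reactants: 21 5-[(8Z,10R)-10-hydroxypentadec-8-en-1-yl]benzene-1,3-diol
Product: 22 (6R,7Z)-15-[3,5-bis(triisopropylsilyloxy)phenyl]pentadec-7-en-6-ol
Conditions: TIPSCl (2.2 equiv), imidazole (5 equiv), DMF, 0 °C → rt
Reagents that add atoms: triisopropylsilyl chloride, CC(C)[Si](Cl)(C(C)C)C(C)C
Why: Under imidazole catalysis the bulky chlorosilane silylates phenols far faster than a hindered secondary alcohol, so both phenols should be capped while the chain hydroxyl stays free, and the resulting arene is symmetric so that the two ring positions flanking the chain become equivalent.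

Step 9
Reactants: 22 (6R,7Z)-15-[3,5-bis(triisopropylsilyloxy)phenyl]pentadec-7-en-6-ol
Product: 23 (6R,7Z)-15-[2-bromo-3,5-bis(triisopropylsilyloxy)phenyl]pentadec-7-en-6-ol
Conditions: NBS (1.0 equiv), MeCN, 0 °C → rt, dark
Reagents that add atoms: N-bromosuccinimide, O=C1CCC(=O)N1Br
Why: Electrophilic aromatic bromination of a resorcinol diether goes to the position beside the alkyl group that is para to one oxygen and ortho to the other (the site between the two bulky silyloxy groups is shielded), and the activated arene should react faster than the unactivated 1,2-disubstituted alkene under ionic conditions in the dark.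

Step 10
Reactants: 23 (6R,7Z)-15-[2-bromo-3,5-bis(triisopropylsilyloxy)phenyl]pentadec-7-en-6-ol
Product: 25 2-[(8Z,10R)-10-hydroxypentadec-8-en-1-yl]-4,6-bis(triisopropylsilyloxy)benzoic acid, via aryllithium alkoxide 24 (not isolated)
Conditions: t-BuLi (3.2 equiv), THF, −78 °C, 15 min; CO2 (g), −78 → 0 °C; 1 M HCl, 0 °C
Reagents that add atoms: carbon dioxide, O=C=O
Why: The first equivalent of t-BuLi deprotonates the alcohol and two more effect bromine–lithium exchange, the hindered aryllithium is carboxylated by CO2 (the lithium alkyl carbonate formed at the alkoxide reverts to the alcohol on acidification), and at −78 °C the shift of the bulky triisopropylsilyl group from oxygen to the lithiated carbon should be slow.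

Step 11
Reactants: 25 2-[(8Z,10R)-10-hydroxypentadec-8-en-1-yl]-4,6-bis(triisopropylsilyloxy)benzoic acid
Product: 27 2-[(8Z,10R)-10-acetoxypentadec-8-en-1-yl]-4,6-bis(triisopropylsilyloxy)benzoic acid, via mixed anhydride 26 (not isolated)
Conditions: Ac2O (3 equiv), pyridine, DMAP (0.1 equiv), CH2Cl2, 0 °C → rt; then H2O, THF, rt
Reagents that add atoms: acetic anhydride, CC(=O)OC(C)=O
Why: DMAP-catalysed acetylation of the secondary alcohol leaves its C–O bond intact and so retains the (R) configuration, and the aroyl acetyl mixed anhydride that forms at the doubly ortho-substituted carboxyl group is attacked by water only at its unhindered acetyl carbonyl, so it should revert to the free acid on aqueous treatment.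

Step 12
Reactants: 27 2-[(8Z,10R)-10-acetoxypentadec-8-en-1-yl]-4,6-bis(triisopropylsilyloxy)benzoic acid
Product: 28 2-[(8Z,10R)-10-acetoxypentadec-8-en-1-yl]-4,6-dihydroxybenzoic acid (CNP0288291.1)
Conditions: Bu4NF (3 equiv), AcOH (3 equiv), THF, 0 °C; work-up at pH 3–4, no heating
Reagents that add atoms: none
Why: Aryl silyl ethers, here further activated by the ortho/para carboxyl group, should be cleaved rapidly by acetic acid-buffered fluoride at 0 °C, conditions under which the secondary acetate, the (Z)-allylic system and the easily decarboxylated dihydroxybenzoic acid should all persist.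

**Compound list**
1 | (R)-oct-1-yn-3-ol | CCCCC[C@@H](O)C#C | starting material
2 | (R)-tert-butyldimethyl(oct-1-yn-3-yloxy)silane | CCCCC[C@@H](O[Si](C)(C)C(C)(C)C)C#C | intermediate
3 | 1,7-dibromoheptane | BrCCCCCCCBr | starting material
4 | [(3R)-3-(tert-butyldimethylsilyloxy)oct-1-yn-1-yl]lithium | CCCCC[C@@H](O[Si](C)(C)C(C)(C)C)C#C[Li] | intermediate
5 | (R)-[(15-bromopentadec-7-yn-6-yl)oxy](tert-butyl)dimethylsilane | CCCCC[C@@H](O[Si](C)(C)C(C)(C)C)C#CCCCCCCCBr | intermediate
6 | tert-butyl{[(6R,7Z)-15-bromopentadec-7-en-6-yl]oxy}dimethylsilane | CCCCC[C@@H](O[Si](C)(C)C(C)(C)C)/C=C\CCCCCCCBr | intermediate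
7 | 3-ethoxycyclobut-2-en-1-one | CCOC1=CC(=O)C1 | starting material
8 | {(8Z,10R)-10-[(tert-butyldimethylsilyl)oxy]pentadec-8-en-1-yl}magnesium bromide | Br[Mg]CCCCCCC/C=C\[C@@H](CCCCC)O[Si](C)(C)C(C)(C)C | intermediate
9 | bromomagnesium 1-[(8Z,10R)-10-(tert-butyldimethylsilyloxy)pentadec-8-en-1-yl]-3-ethoxycyclobut-2-en-1-olate (ring carbinol centre unassigned) | CCOC1=CC(CCCCCCC/C=C\[C@@H](CCCCC)O[Si](C)(C)C(C)(C)C)(O[Mg]Br)C1 | intermediate
10 | 3-[(8Z,10R)-10-(tert-butyldimethylsilyloxy)pentadec-8-en-1-yl]cyclobut-2-en-1-one | O=C1C=C(CCCCCCC/C=C\[C@@H](CCCCC)O[Si](C)(C)C(C)(C)C)C1 | intermediate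
11 | 2-(trimethylsilyl)ethanol | C[Si](C)(C)CCO | starting material
12 | trichloroethylene | ClC=C(Cl)Cl | starting material
13 | (E)-[2-(1,2-dichloroethenyloxy)ethyl]trimethylsilane | C[Si](C)(C)CCO/C(Cl)=C\Cl | intermediate
14 | {[2-(trimethylsilyl)ethoxy]ethynyl}lithium | C[Si](C)(C)CCOC#C[Li] | intermediate
15 | [2-(ethynyloxy)ethyl]trimethylsilane | C#COCC[Si](C)(C)C | intermediate
16 | 3-[(8Z,10R)-10-(tert-butyldimethylsilyloxy)pentadec-8-en-1-yl]buta-1,3-dien-1-one | O=C=CC(=C)CCCCCCC/C=C\[C@@H](CCCCC)O[Si](C)(C)C(C)(C)C | intermediate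
17 | 4-[(10Z,12R)-12-(tert-butyldimethylsilyloxy)heptadeca-1,10-dien-2-yl]-3-[2-(trimethylsilyl)ethoxy]cyclobut-2-en-1-one (ring C4 unassigned) | O=C1C=C(OCC[Si](C)(C)C)C1C(=C)CCCCCCC/C=C\[C@@H](CCCCC)O[Si](C)(C)C(C)(C)C | intermediate
18 | (3E)-5-[(8Z,10R)-10-(tert-butyldimethylsilyloxy)pentadec-8-en-1-yl]-3-[2-(trimethylsilyl)ethoxy]hexa-1,3,5-trien-1-one | O=C=C/C(OCC[Si](C)(C)C)=C\C(=C)CCCCCCC/C=C\[C@@H](CCCCC)O[Si](C)(C)C(C)(C)C | intermediate
19 | 5-[(8Z,10R)-10-(tert-butyldimethylsilyloxy)pentadec-8-en-1-yl]-3-[2-(trimethylsilyl)ethoxy]cyclohexa-2,4-dien-1-one | O=C1C=C(OCC[Si](C)(C)C)C=C(CCCCCCC/C=C\[C@@H](CCCCC)O[Si](C)(C)C(C)(C)C)C1 | intermediate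
20 | 3-[(8Z,10R)-10-(tert-butyldimethylsilyloxy)pentadec-8-en-1-yl]-5-[2-(trimethylsilyl)ethoxy]phenol | CCCCC[C@H](/C=C\CCCCCCCc1cc(O)cc(OCC[Si](C)(C)C)c1)O[Si](C)(C)C(C)(C)C | intermediate
21 | 5-[(8Z,10R)-10-hydroxypentadec-8-en-1-yl]benzene-1,3-diol | CCCCC[C@H](/C=C\CCCCCCCc1cc(O)cc(O)c1)O | intermediate
22 | (6R,7Z)-15-[3,5-bis(triisopropylsilyloxy)phenyl]pentadec-7-en-6-ol | CCCCC[C@H](/C=C\CCCCCCCc1cc(O[Si](C(C)C)(C(C)C)C(C)C)cc(O[Si](C(C)C)(C(C)C)C(C)C)c1)O | intermediate
23 | (6R,7Z)-15-[2-bromo-3,5-bis(triisopropylsilyloxy)phenyl]pentadec-7-en-6-ol | CCCCC[C@H](/C=C\CCCCCCCc1cc(O[Si](C(C)C)(C(C)C)C(C)C)cc(O[Si](C(C)C)(C(C)C)C(C)C)c1Br)O | intermediate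
24 | lithium (6R,7Z)-15-[2-lithio-3,5-bis(triisopropylsilyloxy)phenyl]pentadec-7-en-6-olate | CCCCC[C@H](/C=C\CCCCCCCc1cc(O[Si](C(C)C)(C(C)C)C(C)C)cc(O[Si](C(C)C)(C(C)C)C(C)C)c1[Li])O[Li] | intermediate
25 | 2-[(8Z,10R)-10-hydroxypentadec-8-en-1-yl]-4,6-bis(triisopropylsilyloxy)benzoic acid | CCCCC[C@H](/C=C\CCCCCCCc1cc(O[Si](C(C)C)(C(C)C)C(C)C)cc(O[Si](C(C)C)(C(C)C)C(C)C)c1C(=O)O)O | intermediate
26 | acetic 2-[(8Z,10R)-10-acetoxypentadec-8-en-1-yl]-4,6-bis(triisopropylsilyloxy)benzoic anhydride | CCCCC[C@H](/C=C\CCCCCCCc1cc(O[Si](C(C)C)(C(C)C)C(C)C)cc(O[Si](C(C)C)(C(C)C)C(C)C)c1C(=O)OC(C)=O)OC(C)=O | intermediate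
27 | 2-[(8Z,10R)-10-acetoxypentadec-8-en-1-yl]-4,6-bis(triisopropylsilyloxy)benzoic acid | CCCCC[C@H](/C=C\CCCCCCCc1cc(O[Si](C(C)C)(C(C)C)C(C)C)cc(O[Si](C(C)C)(C(C)C)C(C)C)c1C(=O)O)OC(C)=O | intermediate
28 | 2-[(8Z,10R)-10-acetoxypentadec-8-en-1-yl]-4,6-dihydroxybenzoic acid | CCCCC[C@H](/C=C\CCCCCCCc1cc(O)cc(O)c1C(=O)O)OC(C)=O | target

**Step count and risks**

Total step count: 12. Longest linear sequence: 11 steps (1 to 28 through steps 1–4 and 6–12); step 5 is a one-step side branch.

Steps most likely to fail: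

1. Step 6 (key step). The ynol ether 15 may fragment by retro-ene loss of ketene, or oligomerise, before it is captured. Vinylketene 16 may also be consumed by dimerisation or by acylating the phenol as it forms, so that conversion to 20 stalls.
 Fallback: the arene is bought instead of built. Commercial 5-bromobenzene-1,3-diol is silylated (TIPSCl, imidazole, DMF) to 1-bromo-3,5-bis(triisopropylsilyloxy)benzene F1. Setting out from Grignard reagent 8 (made from 6 as in step 4), transmetalation with ZnCl2 in THF gives {(8Z,10R)-10-[(tert-butyldimethylsilyl)oxy]pentadec-8-en-1-yl}zinc chloride F2. Negishi coupling of F1 with F2 (Pd(OAc)2, SPhos, THF, rt → 50 °C) should give tert-butyl{[(6R,7Z)-15-[3,5-bis(triisopropylsilyloxy)phenyl]pentadec-7-en-6-yl]oxy}dimethylsilane F3. Methanolysis of the secondary alkyl TBS ether with catalytic camphorsulfonic acid in MeOH/CH2Cl2 at 0 °C, which aryl triisopropylsilyl ethers should survive, comes back to the route at 22.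

2. Step 7. Fragmentation of the 2-(trimethylsilyl)ethyl ether may be slow because the group that has to leave is an electron-rich resorcinolate, and the substrate may then decompose under the basic conditions at the temperature needed.
 Fallback: the ether cleavage is postponed until the ring carries the carboxyl group, and the final differentiation is done with acetates. Setting out from 20, Mitsunobu etherification with 11 (PPh3, DIAD, THF) gives the symmetric tert-butyl{[(6R,7Z)-15-{3,5-bis[2-(trimethylsilyl)ethoxy]phenyl}pentadec-7-en-6-yl]oxy}dimethylsilane F4. NBS in MeCN gives tert-butyl{[(6R,7Z)-15-{2-bromo-3,5-bis[2-(trimethylsilyl)ethoxy]phenyl}pentadec-7-en-6-yl]oxy}dimethylsilane F5. Treatment with t-BuLi (2.1 equiv, THF, −78 °C), then CO2 and HCl work-up, gives 2-[(8Z,10R)-10-(tert-butyldimethylsilyloxy)pentadec-8-en-1-yl]-4,6-bis[2-(trimethylsilyl)ethoxy]benzoic acid F6. Bu4NF in DMF at 60 °C now expels phenoxides that are conjugated with the carboxyl group, and should cleave both aryl ethers and the TBS ether to 2,4-dihydroxy-6-[(8Z,10R)-10-hydroxypentadec-8-en-1-yl]benzoic acid F7. Ac2O/pyridine with aqueous work-up gives 2,4-diacetoxy-6-[(8Z,10R)-10-acetoxypentadec-8-en-1-yl]benzoic acid F8. NH4OAc in aqueous MeOH at rt, which cleaves phenolic acetates much faster than alkyl acetates, comes back to the route at 28.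

3. Step 10. A silyl group may migrate from oxygen to the lithiated ring carbon (retro-Brook shift), or the aryllithium may be protonated before CO2 is admitted.
 Fallback: the carboxyl group is introduced electrophilically on the free resorcinol, without a halide or an aryllithium. Setting out from 21, Kolbe–Schmitt-type carboxylation with methyl magnesium carbonate, Mg(OMe)(OCO2Me), in DMF at 120 °C and cold acidification should give 2,4-dihydroxy-6-[(8Z,10R)-10-hydroxypentadec-8-en-1-yl]benzoic acid F9 (the same compound as F7), carboxylated beside the chain as is known for 5-alkylresorcinols. TIPSCl (3.5 equiv), imidazole, DMF gives triisopropylsilyl 2-[(8Z,10R)-10-hydroxypentadec-8-en-1-yl]-4,6-bis(triisopropylsilyloxy)benzoate F10. Hydrolysis of the silyl ester alone with AcOH/THF/H2O at rt comes back to the route at 25.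

Further compounds
F1 | step 6 | 1-bromo-3,5-bis(triisopropylsilyloxy)benzene | Brc1cc(O[Si](C(C)C)(C(C)C)C(C)C)cc(O[Si](C(C)C)(C(C)C)C(C)C)c1
F2 | step 6 | {(8Z,10R)-10-[(tert-butyldimethylsilyl)oxy]pentadec-8-en-1-yl}zinc chloride | Cl[Zn]CCCCCCC/C=C\[C@@H](CCCCC)O[Si](C)(C)C(C)(C)C
F3 | step 6 | tert-butyl{[(6R,7Z)-15-[3,5-bis(triisopropylsilyloxy)phenyl]pentadec-7-en-6-yl]oxy}dimethylsilane | CCCCC[C@H](/C=C\CCCCCCCc1cc(O[Si](C(C)C)(C(C)C)C(C)C)cc(O[Si](C(C)C)(C(C)C)C(C)C)c1)O[Si](C)(C)C(C)(C)C
F4 | step 7 | tert-butyl{[(6R,7Z)-15-{3,5-bis[2-(trimethylsilyl)ethoxy]phenyl}pentadec-7-en-6-yl]oxy}dimethylsilane | CCCCC[C@H](/C=C\CCCCCCCc1cc(OCC[Si](C)(C)C)cc(OCC[Si](C)(C)C)c1)O[Si](C)(C)C(C)(C)C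
F5 | step 7 | tert-butyl{[(6R,7Z)-15-{2-bromo-3,5-bis[2-(trimethylsilyl)ethoxy]phenyl}pentadec-7-en-6-yl]oxy}dimethylsilane | CCCCC[C@H](/C=C\CCCCCCCc1cc(OCC[Si](C)(C)C)cc(OCC[Si](C)(C)C)c1Br)O[Si](C)(C)C(C)(C)C
F6 | step 7 | 2-[(8Z,10R)-10-(tert-butyldimethylsilyloxy)pentadec-8-en-1-yl]-4,6-bis[2-(trimethylsilyl)ethoxy]benzoic acid | CCCCC[C@H](/C=C\CCCCCCCc1cc(OCC[Si](C)(C)C)cc(OCC[Si](C)(C)C)c1C(=O)O)O[Si](C)(C)C(C)(C)C
F7 | step 7 | 2,4-dihydroxy-6-[(8Z,10R)-10-hydroxypentadec-8-en-1-yl]benzoic acid | CCCCC[C@H](/C=C\CCCCCCCc1cc(O)cc(O)c1C(=O)O)O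
F8 | step 7 | 2,4-diacetoxy-6-[(8Z,10R)-10-acetoxypentadec-8-en-1-yl]benzoic acid | CCCCC[C@H](/C=C\CCCCCCCc1cc(OC(C)=O)cc(OC(C)=O)c1C(=O)O)OC(C)=O
F9 | step 10 | 2,4-dihydroxy-6-[(8Z,10R)-10-hydroxypentadec-8-en-1-yl]benzoic acid | CCCCC[C@H](/C=C\CCCCCCCc1cc(O)cc(O)c1C(=O)O)O
F10 | step 10 | triisopropylsilyl 2-[(8Z,10R)-10-hydroxypentadec-8-en-1-yl]-4,6-bis(triisopropylsilyloxy)benzoate | CCCCC[C@H](/C=C\CCCCCCCc1cc(O[Si](C(C)C)(C(C)C)C(C)C)cc(O[Si](C(C)C)(C(C)C)C(C)C)c1C(=O)O[Si](C(C)C)(C(C)C)C(C)C)O
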